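The earlier runs and the new flask stem from a simulated flask for substances that don't exist; noise was put on by code.

1. The pitfall is to treat a catalyst as a valve: raise [X] by some factor and every time constant falls by that factor. This bench rule says that time × [X] stays constant.

| setting | noon | autumn | dawn | flask |
|---|---|---|---|---|
| Q | 0.25 M | 0.25 M | 0.25 M | 0.25 M |
| Z | 0.25 M | 0.25 M | 0.25 M | 0.25 M |
| G | 0.50 M | 0.50 M | 0.75 M | 0.500 M |
| X | 0.090 mM | 0.36 mM | 0.18 mM | 0.18 mM |
| remark | run made earlier | run made earlier | run made earlier |  |
| time |  |  |  | 80 min |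

| run | time / min | Q / % | Z / % | D / % |
|---|---|---|---|---|
| noon | 8.00 | 22 | 40 | 23 |
| noon | 12.0 | 22 | 42 | 30 |
| noon | 20.0 | 16 | 34 | 32 |
| noon | 40.0 | 7 | 32 | 43 |
| noon | 60.0 | 2 | 20 | 52 |
| noon | 90.0 | 7 | 18 | 47 |
| autumn | 15.0 | 9 | 30 | 39 |
| autumn | 30.0 | 4 | 23 | 45 |
| autumn | 50.0 | 0 | 16 | 51 |
| autumn | 60.0 | 0 | 14 | 55 |
| autumn | 80.0 | 1 | 11 | 52 |
| autumn | 90.0 | 0 | 12 | 52 |
| dawn | 20.0 | 3 | 25 | 46 |
| dawn | 40.0 | 3 | 12 | 50 |
| dawn | 60.0 | 4 | 8 | 51 |
| dawn | 80.0 | 0 | 8 | 51 |
| dawn | 90.0 | 0 | 4 | 52 |

(each reading ± 2 percentage points)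

- part of the Q and Z charged together that has reacted at 80 min
- excess of D over L in the product at 80 min
- excess of Z over Q among what is left of the two at 80 min

- X is single-handed; Q and Z are mirror images of each other, charged as a racemate, each of them at the stated concentration
- an excess is below zero if the other one leads

2. Noon, autumn and the new flask share their charges of Q, Z and G and differ in [X]. If [X] acts as one factor on the clock, their curves are one curve with a stretched time axis, and the rule demands a stretch of 4.00 from noon to autumn.

3. Match Z across the two runs. Noon reads 32% at 40.0 min, and autumn, slightly ahead, reads 30% at 15.0 min. Noon then reads 20% at 60.0 min, and autumn, slightly behind, reads 23% at 30.0 min. Averaged in logarithms, the two time ratios give a stretch of 2.31, which is less than the rule demands. So the rule has already failed across this span of [X].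

4. Now go to logarithms. The logarithm of the stretch over the logarithm of the [X] ratio is the average order in X between noon and autumn: 0.604, a reading that carries the scatter of Z. Two values of [X] give this average slope and cannot show whether the slope bends between them.

5. The new flask has half the [X] of autumn, so by my reckoning its 80 min equals autumn at 52.6 min. The nearest autumn reading, at 50.0 min, gives 84.0% reacted and a product excess of 21.4%.

6. The forecast takes “the order in X is about one half” and gives 85%, 16.4% and 92%.

The flask gives 81.7%, 22.9% and 77.6%. At 80.0 min, 66.1% of its catalyst stood as E and 33.9% as X.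

    G + X + Q → X + D (k = 4300 L² mol⁻² min⁻¹)
    2 X ⇌ E, settled at all times (K = 16000 L mol⁻¹)
    G + X + Z → X + L (k = 1200 L² mol⁻² min⁻¹)
    Q ⇌ Z (k = 0.00160 min⁻¹)

Now use the order once more, on a neighbour flask charged with 1.1 × 10⁻⁴ M of X and otherwise like the new flask. With 0.604, its 80 min equals autumn at 39.1 min, which lies between the autumn readings of Z, 23% at 30.0 min and 16% at 50.0 min. The neighbour holds Z at 19.2%.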